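**Plan**

- Retrosynthesis: the benzoyl enol and the neighbouring ring C–OH are folded back into a 3-phenylisoxazole (temporary N–O bond). One prenyl group on the quaternary carbon is traced to a CH2–CH(OH)–CH2OSi arm. The carbocycle is then cut at two bonds: quaternary C–C(=O) on the benzoyl side and C(=O)–C(prenyl) on the other side.
- This gives a two-carbon piece, an α-geranyl γ-butyrolactone (its C=O and α-carbon become the ring C=O and the quaternary carbon; its ring O–C(=O) bond is temporary), and a four-carbon piece, 5-(4-methylpent-3-enyl)-3-phenylisoxazole-4-carbonyl chloride.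
- Enabling feature: the ring carbon that carries geranyl and prenyl lies between two ring ketones, so with one of them it is a latent ester enolate/acyl donor pair. The other four ring carbons with the benzoyl group are a 2-acyl-1,3-diketone, whose isoxazole form has an acidic 5-CH2 and an electrophilic 4-carbonyl.
- Forward: lateral prenylation of the isoxazole acid and geranylation of the chiral lactone; a one-pot C-acylation/lateral-anion Claisen condensation closes the only carbocycle and opens the lactone. The arm is then turned into prenyl (desilylation, glycol cleavage, Wittig), and N–O cleavage plus hydrolysis unveil the benzoyl triketone.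
- Stereochemistry: the single stereocentre is set in the acylation, anti to the CH2OSi arm of the (R)-lactone (chiral pool). Geranyl and prenyl never have to be told apart, because the second prenyl is built afterwards from the lactone carbons.

Key step: step 5

Remark: the target is drawn as one enol tautomer of a 2-benzoylcyclohexane-1,3,5-trione; the tautomers interconvert, and the configuration of the quaternary carbon does not depend on the tautomer drawn. TBDPS = tert-butyldiphenylsilyl.

**Route**

Step 1
Reactants: 1 5-methyl-3-phenyl-1,2-oxazole-4-carboxylic acid; 2 prenyl bromide (1-bromo-3-methylbut-2-ene)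
Product: 3 5-(4-methylpent-3-en-1-yl)-3-phenyl-1,2-oxazole-4-carboxylic acid
Conditions: n-BuLi (2.2 equiv), THF, −78 °C; then 2 (1.2 equiv), −78 to 0 °C; 1 M HCl work-up
Reagents that add atoms: none
Why: Carboxylate-directed lateral lithiation should give the dianion at the 5-methyl group (the most acidic C–H, vinylogous to the ring C=N), which is alkylated by SN2 at the primary carbon of the allylic bromide (lateral metalation–alkylation of a 5-methylisoxazole).

Step 2
Reactants: 3 5-(4-methylpent-3-en-1-yl)-3-phenyl-1,2-oxazole-4-carboxylic acid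
Product: 4 5-(4-methylpent-3-en-1-yl)-3-phenyl-1,2-oxazole-4-carbonyl chloride
Conditions: (COCl)2 (1.3 equiv), DMF (cat.), CH2Cl2, 0 °C to rt; evaporate, use crude
Reagents that add atoms: oxalyl chloride, O=C(Cl)C(Cl)=O
Why: Acid chloride formation through the Vilsmeier-type chloroiminium species from catalytic DMF is mild enough to leave the trisubstituted olefin and the isoxazole untouched.

Step 3
Reactants: 5 (5R)-5-(hydroxymethyl)dihydrofuran-2(3H)-one
Product: 6 (5R)-5-(TBDPS-oxymethyl)dihydrofuran-2(3H)-one
Conditions: tert-butyl(chloro)diphenylsilane (1.1 equiv), imidazole (2 equiv), DMF, rt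
Reagents that add atoms: tert-butyl(chloro)diphenylsilane, CC(C)(C)[Si](Cl)(c1ccccc1)c1ccccc1
Why: Imidazole-mediated silylation of the primary alcohol installs the bulky arm that later shields one face of the lactone enolate and can be removed without acid.

Step 4
Reactants: 6 (5R)-5-(TBDPS-oxymethyl)dihydrofuran-2(3H)-one; 7 geranyl bromide ((2E)-1-bromo-3,7-dimethylocta-2,6-diene)
Product: 8 (3S,5R)-3-geranyl-5-(TBDPS-oxymethyl)dihydrofuran-2(3H)-one
Conditions: LiN(iPr)2 (1.05 equiv), THF, −78 °C; then 7 (1.2 equiv), −78 to −30 °C; aq. NH4Cl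
Reagents that add atoms: none
Why: SN2 alkylation of the lactone lithium enolate by the primary allylic bromide should enter trans to the C5 arm, and the new C3 centre is of no consequence because it is planarized again in step 5.

Step 5
Reactants: 8 (3S,5R)-3-geranyl-5-(TBDPS-oxymethyl)dihydrofuran-2(3H)-one; 4 5-(4-methylpent-3-en-1-yl)-3-phenyl-1,2-oxazole-4-carbonyl chloride
Product: 10 (5S)-5-geranyl-6-hydroxy-5-[(2R)-2-hydroxy-3-(TBDPS-oxy)propyl]-7-prenyl-3-phenyl-1,2-benzoxazol-4(5H)-one, via C-acylated lactone 9 (not isolated)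
Conditions: 8 (1.05 equiv), LiN(iPr)2 (1.05 equiv), THF, −78 °C; cannulate into 4 (1.0 equiv) in THF, −78 °C; then LiN(SiMe3)2 (2.3 equiv), −78 to 0 °C; sat. aq. NH4Cl
Reagents that add atoms: none
Why: The lithium enolate of 8, whose geometry is fixed by the lactone ring, is C-acylated by acid chloride 4 to give 9 (first new bond, quaternary carbon to the isoxazolyl C=O); LiN(SiMe3)2 then deprotonates the CH2 on C5 of the isoxazole, now vinylogously activated by the 4-keto group and the only acidic C–H left, and this lateral carbanion adds to the lactone carbonyl, whose tetrahedral intermediate expels the ring oxygen as the side-chain alkoxide (second new bond, ring C=O to the prenyl-bearing carbon). The closest known reaction types are the C-acylation of α-substituted lactone enolates by acid chlorides and the Claisen/Dieckmann condensation of laterally metalated 5-alkylisoxazole-4-carbonyl or ortho-toluoyl compounds with esters. The carbocycle closes in the 6-(enolendo)-exo-trig mode on the ester carbonyl, the alternative attack through the isoxazole C4 being impossible (four-membered ring). The quaternary stereocentre is created in the acylation under substrate control: the acid chloride enters the enolate face anti to the C5 silyloxymethyl arm, so the (5R) centre from the chiral pool decides it, and because the second prenyl group is at this point still the lactone CH2–CH–O unit, geranyl and prenyl never have to be distinguished. The step needs C- over O-acylation (lithium enolate in THF at −78 °C, inverse addition to keep enolate away from product) and acylation before lactone opening (the facial bias exists only while the ring is intact), which the staged addition of the two bases secures. The liberated alkoxide cannot undo the ring by retro-Claisen attack because the product sits as its delocalized enolate until the quench.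

Step 6
Reactants: 10 (5S)-5-geranyl-6-hydroxy-5-[(2R)-2-hydroxy-3-(TBDPS-oxy)propyl]-7-prenyl-3-phenyl-1,2-benzoxazol-4(5H)-one
Product: 11 (5S)-5-[(2R)-2,3-dihydroxypropyl]-5-geranyl-6-hydroxy-7-prenyl-3-phenyl-1,2-benzoxazol-4(5H)-one
Conditions: Bu4NF (2.5 equiv), AcOH (2.5 equiv), THF, 0 °C to rt
Reagents that add atoms: none
Why: Fluoride cleaves the Si–O bond of the primary silyl ether under buffered, non-acidic conditions, so neither the olefins nor the enol and the neighbouring secondary alcohol are exposed to acid-induced cyclization.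

Step 7
Reactants: 11 (5S)-5-[(2R)-2,3-dihydroxypropyl]-5-geranyl-6-hydroxy-7-prenyl-3-phenyl-1,2-benzoxazol-4(5H)-one
Product: 12 2-[(5S)-5-geranyl-6-hydroxy-7-prenyl-4-oxo-3-phenyl-4,5-dihydro-1,2-benzoxazol-5-yl]acetaldehyde
Conditions: NaIO4 (1.5 equiv), THF/pH 7 phosphate buffer (2:1), 0 °C
Reagents that add atoms: none
Why: Malaprade glycol cleavage through the cyclic periodate ester removes the terminal carbon as formaldehyde and leaves the aldehyde two carbons away from the quaternary centre, which cannot epimerize.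

Step 8
Reactants: 12 2-[(5S)-5-geranyl-6-hydroxy-7-prenyl-4-oxo-3-phenyl-4,5-dihydro-1,2-benzoxazol-5-yl]acetaldehyde
Product: 13 (5R)-5-geranyl-6-hydroxy-5,7-diprenyl-3-phenyl-1,2-benzoxazol-4(5H)-one
Conditions: isopropyltriphenylphosphonium iodide (3.2 equiv), n-BuLi (3.0 equiv), THF, 0 °C; then 12, −78 °C to rt; aq. NH4Cl
Reagents that add atoms: isopropyltriphenylphosphonium iodide, CC(C)[P+](c1ccccc1)(c1ccccc1)c1ccccc1.[I-]
Why: In this Wittig olefination the first equivalent of the non-stabilized isopropylidene ylide deprotonates the ring enol (whose enolate shields the ring carbonyls) and a further equivalent converts the aldehyde into the symmetrical trisubstituted olefin, for which no E/Z question arises.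

Step 9
Reactants: 13 (5R)-5-geranyl-6-hydroxy-5,7-diprenyl-3-phenyl-1,2-benzoxazol-4(5H)-one
Product: 14 (2E,6R)-2-[amino(phenyl)methylidene]-6-geranyl-3-hydroxy-4,6-diprenylcyclohex-3-ene-1,5-dione
Conditions: Mo(CO)6 (0.6 equiv), MeCN/H2O (10:1), 80 °C
Reagents that add atoms: none
Why: Molybdenum hexacarbonyl binds the isoxazole nitrogen and cleaves the weak N–O bond reductively (known for isoxazoles and tetrahydrobenzisoxazolones) without touching any C=C bond, releasing the ring oxygen as the enol and the nitrogen as a vinylogous amide.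

Step 10
Reactants: 14 (2E,6R)-2-[amino(phenyl)methylidene]-6-geranyl-3-hydroxy-4,6-diprenylcyclohex-3-ene-1,5-dione
Product: 15 kolanone
Conditions: 2 M aq. NaOH, EtOH, 70 °C; then 1 M HCl to pH 3 at 0 °C
Reagents that add atoms: water, O
Why: Alkaline hydrolysis of the vinylogous primary amide (hydroxide addition to the aminobenzylidene carbon, loss of ammonia), the known way from 2-(aminoalkylidene)cyclohexane-1,3-diones to 2-acyl-1,3-diones, is chosen because the prenyl and geranyl olefins tolerate base but not acid, and the quaternary centre is not involved.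

**Compound list**

1 | 5-methyl-3-phenyl-1,2-oxazole-4-carboxylic acid | Cc1onc(-c2ccccc2)c1C(=O)O | starting material
2 | 1-bromo-3-methylbut-2-ene (prenyl bromide) | CC(C)=CCBr | starting material
3 | 5-(4-methylpent-3-en-1-yl)-3-phenyl-1,2-oxazole-4-carboxylic acid | CC(C)=CCCc1onc(-c2ccccc2)c1C(=O)O | intermediate
4 | 5-(4-methylpent-3-en-1-yl)-3-phenyl-1,2-oxazole-4-carbonyl chloride | CC(C)=CCCc1onc(-c2ccccc2)c1C(=O)Cl | intermediate
5 | (5R)-5-(hydroxymethyl)dihydrofuran-2(3H)-one | O=C1CC[C@H](CO)O1 | starting material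
6 | (5R)-5-{[tert-butyl(diphenyl)silyl]oxymethyl}dihydrofuran-2(3H)-one | O=C1CC[C@H](CO[Si](c2ccccc2)(c2ccccc2)C(C)(C)C)O1 | intermediate
7 | (2E)-1-bromo-3,7-dimethylocta-2,6-diene (geranyl bromide) | CC(C)=CCC/C(C)=C/CBr | starting material
8 | (3S,5R)-5-{[tert-butyl(diphenyl)silyl]oxymethyl}-3-[(2E)-3,7-dimethylocta-2,6-dien-1-yl]dihydrofuran-2(3H)-one (geranyl trans to the silyloxymethyl arm) | CC(C)=CCC/C(C)=C/C[C@H]1C[C@H](CO[Si](c2ccccc2)(c2ccccc2)C(C)(C)C)OC1=O | intermediate
9 | (3R,5R)-5-{[tert-butyl(diphenyl)silyl]oxymethyl}-3-[(2E)-3,7-dimethylocta-2,6-dien-1-yl]-3-{[5-(4-methylpent-3-en-1-yl)-3-phenyl-1,2-oxazol-4-yl]carbonyl}dihydrofuran-2(3H)-one (acyl group trans to the silyloxymethyl arm) | CC(C)=CCC/C(C)=C/C[C@]1(C(=O)c2c(CCC=C(C)C)onc2-c2ccccc2)C[C@H](CO[Si](c2ccccc2)(c2ccccc2)C(C)(C)C)OC1=O | intermediate (not isolated)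
10 | (5S)-5-[(2R)-3-{[tert-butyl(diphenyl)silyl]oxy}-2-hydroxypropyl]-5-[(2E)-3,7-dimethylocta-2,6-dien-1-yl]-6-hydroxy-7-(3-methylbut-2-en-1-yl)-3-phenyl-1,2-benzoxazol-4(5H)-one | CC(C)=CCC/C(C)=C/C[C@]1(C[C@@H](O)CO[Si](c2ccccc2)(c2ccccc2)C(C)(C)C)C(O)=C(CC=C(C)C)c2onc(-c3ccccc3)c2C1=O | intermediate
11 | (5S)-5-[(2R)-2,3-dihydroxypropyl]-5-[(2E)-3,7-dimethylocta-2,6-dien-1-yl]-6-hydroxy-7-(3-methylbut-2-en-1-yl)-3-phenyl-1,2-benzoxazol-4(5H)-one | CC(C)=CCC/C(C)=C/C[C@]1(C[C@@H](O)CO)C(O)=C(CC=C(C)C)c2onc(-c3ccccc3)c2C1=O | intermediate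
12 | 2-[(5S)-5-[(2E)-3,7-dimethylocta-2,6-dien-1-yl]-6-hydroxy-7-(3-methylbut-2-en-1-yl)-4-oxo-3-phenyl-4,5-dihydro-1,2-benzoxazol-5-yl]acetaldehyde | CC(C)=CCC/C(C)=C/C[C@]1(CC=O)C(O)=C(CC=C(C)C)c2onc(-c3ccccc3)c2C1=O | intermediate
13 | (5R)-5-[(2E)-3,7-dimethylocta-2,6-dien-1-yl]-6-hydroxy-5,7-bis(3-methylbut-2-en-1-yl)-3-phenyl-1,2-benzoxazol-4(5H)-one | CC(C)=CCC/C(C)=C/C[C@]1(CC=C(C)C)C(O)=C(CC=C(C)C)c2onc(-c3ccccc3)c2C1=O | intermediate
14 | (2E,6R)-2-[amino(phenyl)methylidene]-6-[(2E)-3,7-dimethylocta-2,6-dien-1-yl]-3-hydroxy-4,6-bis(3-methylbut-2-en-1-yl)cyclohex-3-ene-1,5-dione | CC(C)=CCC/C(C)=C/C[C@]1(CC=C(C)C)C(=O)C(CC=C(C)C)=C(O)/C(=C(\N)c2ccccc2)C1=O | intermediate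
15 | kolanone, (2E,6R)-6-[(2E)-3,7-dimethylocta-2,6-dien-1-yl]-3-hydroxy-2-[hydroxy(phenyl)methylidene]-4,6-bis(3-methylbut-2-en-1-yl)cyclohex-3-ene-1,5-dione | CC(C)=CCC/C(C)=C/C[C@]1(CC=C(C)C)C(=O)C(CC=C(C)C)=C(O)/C(=C(\O)c2ccccc2)C1=O | target

**Step count and risks**

Total steps: 10. Longest linear sequence: 8 steps (from 5 through steps 3, 4, 5–10; equally from 1 through steps 1, 2, 5–10).

Steps most likely to fail:

1. Step 5. The hindered tetrasubstituted enolate may be acylated on oxygen by the flanked heteroaroyl chloride, or proton transfer from the lateral CH2 of 9 to unreacted enolate may stop the acylation halfway. Fallback (sets out from 4 and 8, returns at 9 and then 10): the C–C bond is made by an aldol addition, which has no O- versus C-ambiguity, and the oxidation level is adjusted afterwards. Acid chloride 4 is reduced with LiAlH(OtBu)3 (THF, −78 °C) to 5-(4-methylpent-3-en-1-yl)-3-phenyl-1,2-oxazole-4-carbaldehyde F1. The lithium enolate of 8 (LiN(iPr)2, THF, −78 °C) should add to it anti to the silyloxymethyl arm to give the β-hydroxy lactone (3R,5R)-5-(TBDPS-oxymethyl)-3-geranyl-3-{hydroxy[5-(4-methylpent-3-en-1-yl)-3-phenyl-1,2-oxazol-4-yl]methyl}dihydrofuran-2(3H)-one F2 (carbinol epimers, both usable). Dess–Martin periodinane (CH2Cl2, NaHCO3) then gives 9, now isolated, and LiN(SiMe3)2 (2.3 equiv, THF, −78 to 0 °C) closes the ring to 10 as in the second stage of step 5.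

2. Step 10. Under the basic conditions the substrate is an enolate anion, so hydroxide addition to the aminobenzylidene carbon may be too slow; at the forcing temperature then needed, retro-Claisen opening of the non-enolizable 1,3-diketone can compete. Fallback (sets out from 13, returns at 15): the ring enol is capped before the nitrogen is exposed, so that the vinylogous amide is neutral and its hydroxide adduct is a stabilized 1,3-diketonate. Compound 13 is O-methylated with trimethylsilyldiazomethane (toluene/MeOH, 0 °C) to (5R)-5-geranyl-6-methoxy-5,7-diprenyl-3-phenyl-1,2-benzoxazol-4(5H)-one F4. Mo(CO)6 (MeCN/H2O, 80 °C) then gives (2E,6R)-2-[amino(phenyl)methylidene]-6-geranyl-5-methoxy-4,6-diprenylcyclohex-4-ene-1,3-dione F5. Aqueous NaOH in EtOH at 50 °C should remove ammonia and then saponify the vinylogous methyl ester to give 15 after acidification.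

3. Step 8. The acidic enol consumes ylide, and the resulting ring enolate may add to the neighbouring aldehyde (intramolecular aldol), or the aldehyde may rest as a cyclic hemiacetal with the enol oxygen, so that olefination stalls. Fallback (sets out from 12, returns at 13): the olefin is built without a basic ylide. Non-basic methylenation of 12 with Cp2TiMe2 (toluene, 65 °C) should give (5R)-5-allyl-5-geranyl-6-hydroxy-7-prenyl-3-phenyl-1,2-benzoxazol-4(5H)-one F3. Cross-metathesis with 2-methyl-2-butene (second-generation Hoveyda–Grubbs catalyst, CH2Cl2, 40 °C) converts the allyl group into prenyl and returns to 13, the trisubstituted olefins of geranyl and prenyl being spectators.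

**Further compounds**

F1 | step 5 | 5-(4-methylpent-3-en-1-yl)-3-phenyl-1,2-oxazole-4-carbaldehyde | CC(C)=CCCc1onc(-c2ccccc2)c1C=O
F2 | step 5 | (3R,5R)-5-{[tert-butyl(diphenyl)silyl]oxymethyl}-3-[(2E)-3,7-dimethylocta-2,6-dien-1-yl]-3-{hydroxy[5-(4-methylpent-3-en-1-yl)-3-phenyl-1,2-oxazol-4-yl]methyl}dihydrofuran-2(3H)-one (carbinol epimers) | CC(C)=CCC/C(C)=C/C[C@]1(C(O)c2c(CCC=C(C)C)onc2-c2ccccc2)C[C@H](CO[Si](c2ccccc2)(c2ccccc2)C(C)(C)C)OC1=O
F3 | step 8 | (5R)-5-[(2E)-3,7-dimethylocta-2,6-dien-1-yl]-6-hydroxy-7-(3-methylbut-2-en-1-yl)-3-phenyl-5-(prop-2-en-1-yl)-1,2-benzoxazol-4(5H)-one | CC(C)=CCC/C(C)=C/C[C@]1(CC=C)C(O)=C(CC=C(C)C)c2onc(-c3ccccc3)c2C1=O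
F4 | step 10 | (5R)-5-[(2E)-3,7-dimethylocta-2,6-dien-1-yl]-6-methoxy-5,7-bis(3-methylbut-2-en-1-yl)-3-phenyl-1,2-benzoxazol-4(5H)-one | CC(C)=CCC/C(C)=C/C[C@]1(CC=C(C)C)C(OC)=C(CC=C(C)C)c2onc(-c3ccccc3)c2C1=O
F5 | step 10 | (2E,6R)-2-[amino(phenyl)methylidene]-6-[(2E)-3,7-dimethylocta-2,6-dien-1-yl]-5-methoxy-4,6-bis(3-methylbut-2-en-1-yl)cyclohex-4-ene-1,3-dione | CC(C)=CCC/C(C)=C/C[C@]1(CC=C(C)C)C(OC)=C(CC=C(C)C)C(=O)/C(=C(\N)c2ccccc2)C1=O
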